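**Plan**
- Retrosynthesis: the sulfate O–S bond and the six benzyl ethers are cut first. The luteolin pyranone ring is then opened at C4a''–C4'', C4''–C3'' and O1''–C2'', giving an o-iodophenol, CO and an arylacetylene.
- Enabling feature: the luteolin A ring (C4a''–C8a'') is a phloroglucinol ring bonded to flavanone C3 through C8''. As a 4-benzyloxy-2,6-dihydroxyphenyl group it has a mirror plane through C1/C4, so iodination at either open position gives one compound; the hydroxyl next to iodine becomes O1'' and the other is left as the only free 7''-OH.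
- Further cuts: C–I, two MOM ethers, then O1–C2 and C2–C3 of the flavanone (deoxybenzoin + 4-benzyloxybenzaldehyde). The deoxybenzoin comes from an isoflavone (C3–aryl bond by Negishi coupling on a 3-iodochromone) by loss of C2 as formate.
- Forward order: phloroglucinol unit armed, coupled to the iodochromone, chromone opened, flavanone C ring closed, resolved, resorcinol unmasked and iodinated, flavone pyranone ring closed last, sulfation, debenzylation.
- Stereochemistry: 2,3-trans by equilibration at C3 during ring closure. The absolute (2R,3S) configuration comes from kinetic resolution of the racemic chromanone by asymmetric transfer hydrogenation; later steps avoid strong base so that O1–C2 is not opened.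

Key step: step 12

Remark: the target is drawn as the free aryl hydrogen sulfate; it is carried as its triethylammonium salt and protonated only in the last operation, because aryl hydrogen sulfates hydrolyse under their own acidity.

**Step 1**
Reactants: 1 phloroglucinol
Product: 2 5-(benzyloxy)benzene-1,3-diol
Conditions: BnBr (0.35 equiv), K2CO3, DMF, 0 °C to rt; excess 1 recovered
Reagents that add atoms: benzyl bromide, BrCc1ccccc1
Why: Williamson mono-etherification of a symmetric triol, made selective for the mono-ether by keeping the triol in excess.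

**Step 2**
Reactants: 2 5-(benzyloxy)benzene-1,3-diol
Product: 3 1-(benzyloxy)-3,5-bis(methoxymethoxy)benzene
Conditions: MOMCl (2.5 equiv), i-Pr2NEt, CH2Cl2, 0 °C to rt
Reagents that add atoms: chloromethyl methyl ether, COCCl
Why: Standard acetal protection of both phenols; the MOM groups later serve as directing groups for metalation and are orthogonal to benzyl.

**Step 3**
Reactants: 4 1-(2,4,6-trihydroxyphenyl)ethan-1-one
Product: 5 1-[2,4-bis(benzyloxy)-6-hydroxyphenyl]ethan-1-one
Conditions: BnBr (2.1 equiv), K2CO3, DMF, rt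
Reagents that add atoms: benzyl bromide, BrCc1ccccc1
Why: Williamson etherification in which the hydroxyl hydrogen-bonded to the acetyl carbonyl is the least nucleophilic and stays free with two equivalents of halide.

**Step 4**
Reactants: 5 1-[2,4-bis(benzyloxy)-6-hydroxyphenyl]ethan-1-one
Product: 7 5,7-bis(benzyloxy)-3-iodo-4H-chromen-4-one, via enaminone 6 (not isolated)
Conditions: Me2NCH(OMe)2, 95 °C; concentrate; I2, CHCl3, rt
Reagents that add atoms: N,N-dimethylformamide dimethyl acetal, COC(OC)N(C)C; iodine, II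
Why: Amide-acetal condensation gives the vinylogous amide, and its electrophilic iodination is followed by 6-endo addition–elimination of the phenol with loss of dimethylamine (enaminone iodocyclisation to a 3-iodochromone).

**Step 5**
Reactants: 3 1-(benzyloxy)-3,5-bis(methoxymethoxy)benzene; 7 5,7-bis(benzyloxy)-3-iodo-4H-chromen-4-one
Product: 10 5,7-bis(benzyloxy)-3-[4-(benzyloxy)-2,6-bis(methoxymethoxy)phenyl]-4H-chromen-4-one, via aryllithium 8 (not isolated), via arylzinc chloride 9 (not isolated)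
Conditions: 3, n-BuLi, THF, 0 °C; ZnCl2, 0 °C to rt; then 7, Pd2(dba)3 (2.5 mol %), SPhos (10 mol %), THF, 55 °C
Reagents that add atoms: none
Why: Directed ortho-metalation takes place at the carbon flanked by both MOM ethers, Li-to-Zn exchange gives an arylzinc that tolerates the chromone carbonyl, and Negishi coupling with a biarylphosphine ligand joins the di-ortho-substituted aryl group to C3.

**Step 6**
Reactants: 10 5,7-bis(benzyloxy)-3-[4-(benzyloxy)-2,6-bis(methoxymethoxy)phenyl]-4H-chromen-4-one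
Product: 11 1-[2,4-bis(benzyloxy)-6-hydroxyphenyl]-2-[4-(benzyloxy)-2,6-bis(methoxymethoxy)phenyl]ethan-1-one
Conditions: KOH (10 % aq), EtOH, reflux; then AcOH to pH 5
Reagents that add atoms: none
Why: Alkaline isoflavone cleavage: hydroxide adds to C2, the pyranone opens to the α-formyl ketone and retro-Claisen loss of formate leaves the 2-hydroxydeoxybenzoin, with benzyl and MOM ethers inert to base.

**Step 7**
Reactants: 11 1-[2,4-bis(benzyloxy)-6-hydroxyphenyl]-2-[4-(benzyloxy)-2,6-bis(methoxymethoxy)phenyl]ethan-1-one; 12 4-(benzyloxy)benzaldehyde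
Product: 14 rac-trans-5,7-bis(benzyloxy)-2-[4-(benzyloxy)phenyl]-3-[4-(benzyloxy)-2,6-bis(methoxymethoxy)phenyl]chroman-4-one, via α-aryl-2'-hydroxychalcone 13 (not isolated)
Conditions: piperidine (2 equiv), EtOH, reflux
Reagents that add atoms: none
Why: Piperidine-mediated Knoevenagel condensation gives the chalcone, which closes by 6-endo-trig oxa-Michael addition, and C3 equilibrates through the enol under the amine so that the diequatorial 2,3-trans isomer should result, as the racemate.

**Step 8**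
Reactants: 14 rac-trans-5,7-bis(benzyloxy)-2-[4-(benzyloxy)phenyl]-3-[4-(benzyloxy)-2,6-bis(methoxymethoxy)phenyl]chroman-4-one
Product: 15 (2R,3S)-5,7-bis(benzyloxy)-2-[4-(benzyloxy)phenyl]-3-[4-(benzyloxy)-2,6-bis(methoxymethoxy)phenyl]chroman-4-one
Conditions: RuCl(TsDPEN)(p-cymene) (2 mol %) of the handedness that leaves 15 unreacted, HCO2H–Et3N (5:2), EtOAc, 35 °C, stopped near 55 % conversion; chromatography
Reagents that add atoms: none
Why: Kinetic resolution by Ru–TsDPEN asymmetric transfer hydrogenation, a known process for racemic flavanones: the catalyst is used as the enantiomer that forms the (4S)-carbinol, which is the axial-attack, all-equatorial product only for the (2S,3R)-ketone, so the (2R,3S)-ketone should be left behind and fixes the absolute configuration.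

**Step 9**
Reactants: 15 (2R,3S)-5,7-bis(benzyloxy)-2-[4-(benzyloxy)phenyl]-3-[4-(benzyloxy)-2,6-bis(methoxymethoxy)phenyl]chroman-4-one
Product: 16 (2R,3S)-5,7-bis(benzyloxy)-2-[4-(benzyloxy)phenyl]-3-[4-(benzyloxy)-2,6-dihydroxyphenyl]chroman-4-one
Conditions: TMSOTf (4 equiv), 2,2'-bipyridyl (6 equiv), MeCN, 0 °C to rt; then H2O
Reagents that add atoms: none
Why: Silyl triflate/bipyridyl cleavage of aryl MOM ethers goes through the aryl silyl ethers and is hydrolysed near neutral pH, which avoids the protic acid that could cyclodehydrate the 2-hydroxyaryl ketone to a benzofuran and leaves benzyl ethers untouched.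

**Step 10**
Reactants: 16 (2R,3S)-5,7-bis(benzyloxy)-2-[4-(benzyloxy)phenyl]-3-[4-(benzyloxy)-2,6-dihydroxyphenyl]chroman-4-one
Product: 17 (2R,3S)-5,7-bis(benzyloxy)-2-[4-(benzyloxy)phenyl]-3-[4-(benzyloxy)-2,6-dihydroxy-3-iodophenyl]chroman-4-one
Conditions: NIS (1.0 equiv), MeCN–CH2Cl2, −30 °C
Reagents that add atoms: N-iodosuccinimide, O=C1CCC(=O)N1I
Why: Electrophilic aromatic iodination of the free resorcinol ring, far more activated than any ether ring; its two open positions are equivalent by symmetry, so one equivalent at low temperature should give a single mono-iodide.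

**Step 11**
Reactants: 18 3,4-bis(benzyloxy)benzaldehyde
Product: 19 1,2-bis(benzyloxy)-4-ethynylbenzene
Conditions: MeC(O)C(N2)P(O)(OMe)2, K2CO3, MeOH, rt
Reagents that add atoms: dimethyl (1-diazo-2-oxopropyl)phosphonate, CC(=O)C(=[N+]=[N-])P(=O)(OC)OC
Why: Ohira–Bestmann (Seyferth–Gilbert) homologation converts the aryl aldehyde into the terminal alkyne under mild carbonate conditions.

**Step 12**
Reactants: 17 (2R,3S)-5,7-bis(benzyloxy)-2-[4-(benzyloxy)phenyl]-3-[4-(benzyloxy)-2,6-dihydroxy-3-iodophenyl]chroman-4-one; 19 1,2-bis(benzyloxy)-4-ethynylbenzene; 20 carbon monoxide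
Product: 23 (2R,3S)-5,7-bis(benzyloxy)-2-[4-(benzyloxy)phenyl]-3-{5-(benzyloxy)-2-[3,4-bis(benzyloxy)phenyl]-7-hydroxy-4-oxo-4H-chromen-8-yl}chroman-4-one, via o-hydroxyaryl ynone 21 (not isolated), via diethylamino enone 22 (not isolated)
Conditions: PdCl2(PPh3)2 (5 mol %), Et2NH (5 equiv), DMF, CO (1 atm), 45 °C
Reagents that add atoms: none
Why: Pd(0) inserts into the C–I bond of 17, CO insertion gives the aroylpalladium species, and amine-assisted alkynyl transfer with reductive elimination gives ynone 21 (C4a''–C4'' and C4''–C3''); diethylamine then adds to the ynone to give the vinylogous amide 22, and the phenol ortho to the acyl group displaces the amine to form O1''–C2''. The closest known reaction is the palladium-catalysed carbonylative Sonogashira annulation of o-iodophenols with terminal alkynes to flavones. The pyranone ring closes in the 6-endo mode (6-endo-dig with respect to the ynone, realised as addition–elimination on the enaminone), which the secondary amine enforces over 5-exo closure to the aurone. No stereocentre is formed; C3 of the chromanone can re-equilibrate to trans, and C2 is kept intact by the moderate temperature and by using an amine and no alkoxide or amidine base, so that O1–C2 is not opened. Carbonylative coupling is favoured over direct coupling by the CO atmosphere, the absence of copper and fast CO insertion into the electron-rich, di-ortho-substituted arylpalladium. Regiochemistry needs no control element: only the hydroxyl next to the former C–I carbon can reach the ynone, and because the aryl ring was symmetric before iodination the other hydroxyl is necessarily the free 7''-OH.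

**Step 13**
Reactants: 23 (2R,3S)-5,7-bis(benzyloxy)-2-[4-(benzyloxy)phenyl]-3-{5-(benzyloxy)-2-[3,4-bis(benzyloxy)phenyl]-7-hydroxy-4-oxo-4H-chromen-8-yl}chroman-4-one
Product: 24 triethylammonium 5-(benzyloxy)-8-{(2R,3S)-5,7-bis(benzyloxy)-2-[4-(benzyloxy)phenyl]-4-oxochroman-3-yl}-2-[3,4-bis(benzyloxy)phenyl]-4-oxo-4H-chromen-7-yl sulfate
Conditions: SO3·pyridine (5 equiv), pyridine, 45 °C; then Et3N
Reagents that add atoms: sulfur trioxide–pyridine complex, [O-]S(=O)(=O)[n+]1ccccc1; triethylamine, CCN(CC)CC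
Why: O-Sulfation of the only free phenol with an amine–SO3 complex; every other oxygen is benzylated or a ring atom, so no regiochemical choice arises, and the monoester is kept as a stable ammonium salt.

**Step 14**
Reactants: 24 triethylammonium 5-(benzyloxy)-8-{(2R,3S)-5,7-bis(benzyloxy)-2-[4-(benzyloxy)phenyl]-4-oxochroman-3-yl}-2-[3,4-bis(benzyloxy)phenyl]-4-oxo-4H-chromen-7-yl sulfate
Product: 26 2-(3,4-dihydroxyphenyl)-8-[(2R,3S)-5,7-dihydroxy-2-(4-hydroxyphenyl)-4-oxochroman-3-yl]-5-hydroxy-4-oxo-4H-chromen-7-yl hydrogen sulfate, via triethylammonium salt 25 (not isolated)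
Conditions: H2 (1 atm), 10 % Pd/C, THF–MeOH, rt; filter; Dowex 50W (H+ form), MeOH–H2O, 0 °C; freeze-dry
Reagents that add atoms: none
Why: Catalytic hydrogenolysis cleaves the six benzyl aryl ethers while the aryl sulfate salt, the flavone double bond and both ketones should survive at 1 atm under neutral conditions, and brief cation exchange in the cold gives the free hydrogen sulfate.

**Compound list**
1 | phloroglucinol (benzene-1,3,5-triol) | Oc1cc(O)cc(O)c1 | starting material
2 | 5-(benzyloxy)benzene-1,3-diol | Oc1cc(O)cc(OCc2ccccc2)c1 | intermediate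
3 | 1-(benzyloxy)-3,5-bis(methoxymethoxy)benzene | COCOc1cc(OCOC)cc(OCc2ccccc2)c1 | intermediate
4 | 1-(2,4,6-trihydroxyphenyl)ethan-1-one | CC(=O)c1c(O)cc(O)cc1O | starting material
5 | 1-[2,4-bis(benzyloxy)-6-hydroxyphenyl]ethan-1-one | CC(=O)c1c(O)cc(OCc2ccccc2)cc1OCc1ccccc1 | intermediate
6 | (E)-1-[2,4-bis(benzyloxy)-6-hydroxyphenyl]-3-(dimethylamino)prop-2-en-1-one | CN(C)/C=C/C(=O)c1c(O)cc(OCc2ccccc2)cc1OCc1ccccc1 | intermediate
7 | 5,7-bis(benzyloxy)-3-iodo-4H-chromen-4-one | O=c1c(I)coc2cc(OCc3ccccc3)cc(OCc3ccccc3)c12 | intermediate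
8 | [4-(benzyloxy)-2,6-bis(methoxymethoxy)phenyl]lithium | [Li]c1c(OCOC)cc(OCc2ccccc2)cc1OCOC | intermediate
9 | [4-(benzyloxy)-2,6-bis(methoxymethoxy)phenyl]zinc chloride | Cl[Zn]c1c(OCOC)cc(OCc2ccccc2)cc1OCOC | intermediate
10 | 5,7-bis(benzyloxy)-3-[4-(benzyloxy)-2,6-bis(methoxymethoxy)phenyl]-4H-chromen-4-one | O=c1c(-c2c(OCOC)cc(OCc3ccccc3)cc2OCOC)coc2cc(OCc3ccccc3)cc(OCc3ccccc3)c12 | intermediate
11 | 1-[2,4-bis(benzyloxy)-6-hydroxyphenyl]-2-[4-(benzyloxy)-2,6-bis(methoxymethoxy)phenyl]ethan-1-one | O=C(Cc1c(OCOC)cc(OCc2ccccc2)cc1OCOC)c1c(O)cc(OCc2ccccc2)cc1OCc1ccccc1 | intermediate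
12 | 4-(benzyloxy)benzaldehyde | O=Cc1ccc(OCc2ccccc2)cc1 | starting material
13 | 1-[2,4-bis(benzyloxy)-6-hydroxyphenyl]-2-[4-(benzyloxy)-2,6-bis(methoxymethoxy)phenyl]-3-[4-(benzyloxy)phenyl]prop-2-en-1-one (alkene geometry not fixed) | O=C(C(=Cc1ccc(OCc2ccccc2)cc1)c1c(OCOC)cc(OCc2ccccc2)cc1OCOC)c1c(O)cc(OCc2ccccc2)cc1OCc1ccccc1 | intermediate
14 | rac-trans-5,7-bis(benzyloxy)-2-[4-(benzyloxy)phenyl]-3-[4-(benzyloxy)-2,6-bis(methoxymethoxy)phenyl]chroman-4-one (both enantiomers written) | O=C1c2c(OCc3ccccc3)cc(OCc3ccccc3)cc2O[C@@H](c2ccc(OCc3ccccc3)cc2)[C@@H]1c1c(OCOC)cc(OCc2ccccc2)cc1OCOC.O=C1c2c(OCc3ccccc3)cc(OCc3ccccc3)cc2O[C@H](c2ccc(OCc3ccccc3)cc2)[C@H]1c1c(OCOC)cc(OCc2ccccc2)cc1OCOC | intermediate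
15 | (2R,3S)-5,7-bis(benzyloxy)-2-[4-(benzyloxy)phenyl]-3-[4-(benzyloxy)-2,6-bis(methoxymethoxy)phenyl]chroman-4-one | O=C1c2c(OCc3ccccc3)cc(OCc3ccccc3)cc2O[C@@H](c2ccc(OCc3ccccc3)cc2)[C@@H]1c1c(OCOC)cc(OCc2ccccc2)cc1OCOC | intermediate
16 | (2R,3S)-5,7-bis(benzyloxy)-2-[4-(benzyloxy)phenyl]-3-[4-(benzyloxy)-2,6-dihydroxyphenyl]chroman-4-one | O=C1c2c(OCc3ccccc3)cc(OCc3ccccc3)cc2O[C@@H](c2ccc(OCc3ccccc3)cc2)[C@@H]1c1c(O)cc(OCc2ccccc2)cc1O | intermediate
17 | (2R,3S)-5,7-bis(benzyloxy)-2-[4-(benzyloxy)phenyl]-3-[4-(benzyloxy)-2,6-dihydroxy-3-iodophenyl]chroman-4-one | O=C1c2c(OCc3ccccc3)cc(OCc3ccccc3)cc2O[C@@H](c2ccc(OCc3ccccc3)cc2)[C@@H]1c1c(O)cc(OCc2ccccc2)c(I)c1O | intermediate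
18 | 3,4-bis(benzyloxy)benzaldehyde | O=Cc1ccc(OCc2ccccc2)c(OCc2ccccc2)c1 | starting material
19 | 1,2-bis(benzyloxy)-4-ethynylbenzene | C#Cc1ccc(OCc2ccccc2)c(OCc2ccccc2)c1 | intermediate
20 | carbon monoxide | [C-]#[O+] | starting material
21 | (2R,3S)-5,7-bis(benzyloxy)-2-[4-(benzyloxy)phenyl]-3-{4-(benzyloxy)-3-[3-(3,4-bis(benzyloxy)phenyl)prop-2-ynoyl]-2,6-dihydroxyphenyl}chroman-4-one | O=C1c2c(OCc3ccccc3)cc(OCc3ccccc3)cc2O[C@@H](c2ccc(OCc3ccccc3)cc2)[C@@H]1c1c(O)cc(OCc2ccccc2)c(C(=O)C#Cc2ccc(OCc3ccccc3)c(OCc3ccccc3)c2)c1O | intermediate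
22 | (2R,3S)-5,7-bis(benzyloxy)-2-[4-(benzyloxy)phenyl]-3-{4-(benzyloxy)-3-[3-(3,4-bis(benzyloxy)phenyl)-3-(diethylamino)prop-2-enoyl]-2,6-dihydroxyphenyl}chroman-4-one (alkene geometry not fixed) | O=C1c2c(OCc3ccccc3)cc(OCc3ccccc3)cc2O[C@@H](c2ccc(OCc3ccccc3)cc2)[C@@H]1c1c(O)cc(OCc2ccccc2)c(C(=O)C=C(N(CC)CC)c2ccc(OCc3ccccc3)c(OCc3ccccc3)c2)c1O | intermediate
23 | (2R,3S)-5,7-bis(benzyloxy)-2-[4-(benzyloxy)phenyl]-3-{5-(benzyloxy)-2-[3,4-bis(benzyloxy)phenyl]-7-hydroxy-4-oxo-4H-chromen-8-yl}chroman-4-one | O=C1c2c(OCc3ccccc3)cc(OCc3ccccc3)cc2O[C@@H](c2ccc(OCc3ccccc3)cc2)[C@@H]1c1c(O)cc(OCc3ccccc3)c2c(=O)cc(-c3ccc(OCc4ccccc4)c(OCc4ccccc4)c3)oc12 | intermediate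
24 | triethylammonium 5-(benzyloxy)-8-{(2R,3S)-5,7-bis(benzyloxy)-2-[4-(benzyloxy)phenyl]-4-oxochroman-3-yl}-2-[3,4-bis(benzyloxy)phenyl]-4-oxo-4H-chromen-7-yl sulfate | O=C1c2c(OCc3ccccc3)cc(OCc3ccccc3)cc2O[C@@H](c2ccc(OCc3ccccc3)cc2)[C@@H]1c1c(OS(=O)(=O)[O-])cc(OCc3ccccc3)c2c(=O)cc(-c3ccc(OCc4ccccc4)c(OCc4ccccc4)c3)oc12.CC[NH+](CC)CC | intermediate
25 | triethylammonium 2-(3,4-dihydroxyphenyl)-8-[(2R,3S)-5,7-dihydroxy-2-(4-hydroxyphenyl)-4-oxochroman-3-yl]-5-hydroxy-4-oxo-4H-chromen-7-yl sulfate | O=C1c2c(O)cc(O)cc2O[C@@H](c2ccc(O)cc2)[C@@H]1c1c(OS(=O)(=O)[O-])cc(O)c2c(=O)cc(-c3ccc(O)c(O)c3)oc12.CC[NH+](CC)CC | intermediate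
26 | 2-(3,4-dihydroxyphenyl)-8-[(2R,3S)-5,7-dihydroxy-2-(4-hydroxyphenyl)-4-oxochroman-3-yl]-5-hydroxy-4-oxo-4H-chromen-7-yl hydrogen sulfate | O=C1c2c(O)cc(O)cc2O[C@@H](c2ccc(O)cc2)[C@@H]1c1c(OS(=O)(=O)O)cc(O)c2c(=O)cc(-c3ccc(O)c(O)c3)oc12 | target

**Totals**
Total step count: 14. Longest linear sequence: 11 steps (steps 1, 2, 5, 6, 7, 8, 9, 10, 12, 13, 14).

**Steps most likely to fail**

Step 8 (kinetic resolution). The rate difference between the enantiomers may be too small, or hydride transfer to the electron-rich carbonyl flanked by the 5-benzyloxy group and the bulky C3 aryl group may be too slow to reach useful conversion. The sense of the resolution would have to be confirmed. Fallback: from 14 to 15 by preparative chromatography on a chiral stationary phase (amylose tris(3,5-dimethylphenylcarbamate), supercritical CO2/alcohol). The unwanted antipode is re-racemised by heating with piperidine in ethanol (retro-oxa-Michael/oxa-Michael, the conditions of step 7) and recycled. This makes no new compound (entry F0).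

Step 12 (carbonylative annulation). Several processes can compete: amine-induced opening of O1–C2 with loss of the C2 configuration, 5-exo closure to the aurone, direct non-carbonylative coupling followed by benzofuran formation, and capture of the aroylpalladium by diethylamine. Fallback: setting out from 17, both phenols are acetylated (Ac2O, pyridine, DMAP, 0 °C) to the diacetate F1. Carbonylative Sonogashira coupling of this compound with 19 at room temperature (PdCl2(PPh3)2, CuI, Et3N, THF, CO 1 atm) gives the diacetoxy ynone F2, so that no free ortho-phenoxide is present during the palladium stage. Short treatment with Et2NH in THF at room temperature then removes both acetates by aminolysis, adds to the ynone and closes the ring 6-endo, returning to 23.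

Step 14 (global debenzylation and protonation). The sulfate may be lost by acid-catalysed hydrolysis during hydrogenolysis or on the acid resin, and over-reduction may occur (saturation of C2''=C3'' or hydrogenolysis of the benzylic O1–C2 bond) on prolonged exposure. Fallback: from 23, reaction with 2,2,2-trichloroethyl chlorosulfate (Et3N, DMAP, THF) gives the neutral, chromatographable aryl 2,2,2-trichloroethyl sulfate F3. Transfer hydrogenolysis (Pd/C, HCO2NH4, MeOH–THF, rt) then removes the six benzyl groups and the trichloroethyl group in one buffered operation to give the ammonium salt of the target F4. Cation exchange in the cold leads back to 26.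

**Further compounds**
F0 | step 8 | none | none
F1 | step 12 | (2R,3S)-5,7-bis(benzyloxy)-2-[4-(benzyloxy)phenyl]-3-[2,6-diacetoxy-4-(benzyloxy)-3-iodophenyl]chroman-4-one | O=C1c2c(OCc3ccccc3)cc(OCc3ccccc3)cc2O[C@@H](c2ccc(OCc3ccccc3)cc2)[C@@H]1c1c(OC(C)=O)cc(OCc2ccccc2)c(I)c1OC(C)=O
F2 | step 12 | (2R,3S)-5,7-bis(benzyloxy)-2-[4-(benzyloxy)phenyl]-3-{2,6-diacetoxy-4-(benzyloxy)-3-[3-(3,4-bis(benzyloxy)phenyl)prop-2-ynoyl]phenyl}chroman-4-one | O=C1c2c(OCc3ccccc3)cc(OCc3ccccc3)cc2O[C@@H](c2ccc(OCc3ccccc3)cc2)[C@@H]1c1c(OC(C)=O)cc(OCc2ccccc2)c(C(=O)C#Cc2ccc(OCc3ccccc3)c(OCc3ccccc3)c2)c1OC(C)=O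
F3 | step 14 | 5-(benzyloxy)-8-{(2R,3S)-5,7-bis(benzyloxy)-2-[4-(benzyloxy)phenyl]-4-oxochroman-3-yl}-2-[3,4-bis(benzyloxy)phenyl]-4-oxo-4H-chromen-7-yl 2,2,2-trichloroethyl sulfate | O=C1c2c(OCc3ccccc3)cc(OCc3ccccc3)cc2O[C@@H](c2ccc(OCc3ccccc3)cc2)[C@@H]1c1c(OS(=O)(=O)OCC(Cl)(Cl)Cl)cc(OCc3ccccc3)c2c(=O)cc(-c3ccc(OCc4ccccc4)c(OCc4ccccc4)c3)oc12
F4 | step 14 | ammonium 2-(3,4-dihydroxyphenyl)-8-[(2R,3S)-5,7-dihydroxy-2-(4-hydroxyphenyl)-4-oxochroman-3-yl]-5-hydroxy-4-oxo-4H-chromen-7-yl sulfate | O=C1c2c(O)cc(O)cc2O[C@@H](c2ccc(O)cc2)[C@@H]1c1c(OS(=O)(=O)[O-])cc(O)c2c(=O)cc(-c3ccc(O)c(O)c3)oc12.[NH4+]
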